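Ring A is a fully substituted benzene in which C2–OH, C3–prenyl, C4–OMe, C5–prenyl and C6–OH follow one another and C1 carries the aroyl group. The route cuts ring A at C1–C2 and C5–C6: a thermal cyclobutenone/ynol ether benzannulation joins a 3-methoxy-2,4-diprenylcyclobutenone (itself a ketene/methoxyalkyne [2+2] adduct) with triisopropylsilyloxyacetylene and, in one operation, delivers ring A with both prenyl groups, the methyl ether, two differentiated oxygens and a single hydrogen at C1. That hydrogen is then lithiated between two MOM ethers and joined to a protected 3-hydroxybenzaldehyde; oxidation and one acidic deprotection complete the benzophenone.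

Key step: step 5

Remark: the target has no stereocentre and is achiral, so no enantiocontrol is required; the sp3 stereocentres of 8, 14, 16 and 23 are racemic and are erased in later steps. Ring A is numbered with C1 as the carbonyl-bearing carbon.

Step 1
Reactants: 1 chloroacetaldehyde dimethyl acetal; 2 prenyl bromide
Product: 4 1-methoxy-5-methylhex-4-en-1-yne, via sodium methoxyacetylide 3 (not isolated)
Conditions: NaNH2 (3.0 equiv), liq. NH3, −33 °C; then 2, −33 °C; NH3 evaporated, pentane/brine, distillation
Reagents that add atoms: none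
Why: Sodium amide removes methanol and then HCl from the chloroacetal (the standard alkoxyacetylene synthesis) and deprotonates the alkyne, and the resulting acetylide is C-alkylated by the primary allylic bromide in an SN2 reaction.

Step 2
Reactants: 5 5-methylhex-4-enoic acid
Product: 6 5-methylhex-4-enoyl chloride
Conditions: (COCl)2, cat. DMF, CH2Cl2, 0 °C → rt; concentrated and used crude
Reagents that add atoms: oxalyl chloride, ClC(=O)C(=O)Cl
Why: Vilsmeier-catalysed conversion of a carboxylic acid into its chloride, under which the isolated trisubstituted alkene should be inert.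

Step 3
Reactants: 6 5-methylhex-4-enoyl chloride; 4 1-methoxy-5-methylhex-4-en-1-yne
Product: 8 3-methoxy-2,4-bis(3-methylbut-2-enyl)cyclobut-2-en-1-one (racemic at C4), via prenylketene 7 (not isolated)
Conditions: 6 (1.5 equiv) added over 4 h to 4 and Et3N (2 equiv), CH2Cl2, rt; cold aq. NaHCO3; Et3N-deactivated silica
Reagents that add atoms: none
Why: Triethylamine dehydrochlorinates 6 to the aldoketene, which undergoes a thermal ketene–alkyne [2+2] cycloaddition in which the nucleophilic prenyl-bearing carbon of the ynol ether attacks the ketene carbonyl carbon, placing methoxy at C3 and the prenyl groups at C2 and C4.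

Step 4
Reactants: 9 acetylene
Product: 12 ethynyloxy(triisopropyl)silane, via lithium acetylide 10 (not isolated), via lithium ethynolate 11 (not isolated)
Conditions: HC≡CH (excess), n-BuLi, THF, −78 °C; t-BuOOLi (from t-BuOOH and LiHMDS), −78 → 0 °C; TIPSOTf, −78 → 0 °C; distillation
Reagents that add atoms: tert-butyl hydroperoxide (used as its lithium salt), CC(C)(C)OO; triisopropylsilyl triflate, CC(C)[Si](OS(=O)(=O)C(F)(F)F)(C(C)C)C(C)C
Why: Electrophilic oxygenation of a lithium acetylide by lithium tert-butyl peroxide gives the ynolate, which the hard, bulky silyl triflate should silylate on oxygen to the silyl ynol ether.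

Step 5
Reactants: 8 3-methoxy-2,4-bis(3-methylbut-2-enyl)cyclobut-2-en-1-one; 12 ethynyloxy(triisopropyl)silane
Product: 17 3-methoxy-2,4-bis(3-methylbut-2-enyl)-5-(triisopropylsilyloxy)phenol, via vinylketene 13 (not isolated), via vinylcyclobutenone 14 (not isolated), via dienylketene 15 (not isolated), via cyclohexadienone 16 (not isolated)
Conditions: 12 (1.5 equiv), degassed toluene, 80 °C then 110 °C, sealed tube, argon
Reagents that add atoms: none
Why: Heating opens the cyclobutenone by a conrotatory 4π electrocyclic reaction (C4 prenyl turning outward) to vinylketene 13, whose ketene unit adds the ynol ether in a [2+2] cycloaddition to give 14, which opens again to dienylketene 15 and closes by a 6π electrocyclisation to dienone 16, which enolises to the phenol. The closest known reaction type is the Danheiser benzannulation in its cyclobutenone/siloxyalkyne form. Ring A is the only ring closed, by the disrotatory 6π electrocyclisation that forms C2–C3 after the [2+2] step has made the C1–C2 and C5–C6 bonds. No stereocentre remains in the product, since the sp3 centres of 14 and 16 are lost on ring opening and aromatisation. The step needs regiocontrol in the ketene–alkyne union, and the polarisation of the ynol ether secures it: its nucleophilic CH terminus bonds to the electrophilic ketene carbonyl carbon (future C2), so the silyloxy carbon lands next to the prenyl-bearing C5 and the only ring hydrogen sits at C1 between the two oxygens. The geometry of 15 needed for closure (vinyl group cis to the ketene) should be reached because opening of 14 is reversible.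

Step 6
Reactants: 17 3-methoxy-2,4-bis(3-methylbut-2-enyl)-5-(triisopropylsilyloxy)phenol
Product: 19 2-methoxy-4,6-bis(methoxymethoxy)-1,3-bis(3-methylbut-2-enyl)benzene, via resorcinol 18 (not isolated)
Conditions: TBAF (1.1 equiv), THF, 0 °C; then i-Pr2NEt, MOMCl (excess), 0 °C → rt
Reagents that add atoms: chloromethyl methyl ether, COCCl
Why: Fluoride cleaves the aryl silyl ether and both phenolic oxygens are then etherified by Williamson-type alkylation, which removes the silyl group before metalation (no O-to-C silyl shift is possible) and leaves one ring hydrogen flanked by two directing groups.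

Step 7
Reactants: 20 3-hydroxybenzaldehyde
Product: 21 3-(methoxymethoxy)benzaldehyde
Conditions: MOMCl, i-Pr2NEt, CH2Cl2, 0 °C → rt
Reagents that add atoms: chloromethyl methyl ether, COCCl
Why: Williamson-type O-alkylation of the phenol under amine base, which leaves the aldehyde untouched.

Step 8
Reactants: 19 2-methoxy-4,6-bis(methoxymethoxy)-1,3-bis(3-methylbut-2-enyl)benzene; 21 3-(methoxymethoxy)benzaldehyde
Product: 23 [4-methoxy-2,6-bis(methoxymethoxy)-3,5-bis(3-methylbut-2-enyl)phenyl][3-(methoxymethoxy)phenyl]methanol (racemic), via aryllithium 22 (not isolated)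
Conditions: n-BuLi (1.1 equiv), THF, 0 °C, 1 h; then 21, −78 → 0 °C; aq. NH4Cl
Reagents that add atoms: none
Why: Directed ortho-metalation at the only aryl hydrogen, which lies between two cooperating MOM ethers, followed by 1,2-addition of the aryllithium to the aldehyde, gives the diarylcarbinol, whose racemic stereocentre is removed in the next step.

Step 9
Reactants: 23 [4-methoxy-2,6-bis(methoxymethoxy)-3,5-bis(3-methylbut-2-enyl)phenyl][3-(methoxymethoxy)phenyl]methanol
Product: 24 [4-methoxy-2,6-bis(methoxymethoxy)-3,5-bis(3-methylbut-2-enyl)phenyl][3-(methoxymethoxy)phenyl]methanone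
Conditions: Dess–Martin periodinane, NaHCO3, CH2Cl2, 0 °C → rt
Reagents that add atoms: none
Why: Dess–Martin oxidation of the doubly benzylic secondary alcohol under buffered conditions that should leave the prenyl alkenes and the MOM acetals intact.

Step 10
Reactants: 24 [4-methoxy-2,6-bis(methoxymethoxy)-3,5-bis(3-methylbut-2-enyl)phenyl][3-(methoxymethoxy)phenyl]methanone
Product: 25 (2,6-dihydroxy-4-methoxy-3,5-bis(3-methylbut-2-enyl)phenyl)(3-hydroxyphenyl)methanone
Conditions: HCl (ca. 1 M in MeOH), 0 °C → rt, monitored closely; aq. NaHCO3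
Reagents that add atoms: none
Why: Acid-catalysed acetal methanolysis should remove all three MOM groups (those ortho to the ketone fastest) under conditions mild enough to avoid addition of the freed phenols to the prenyl double bonds.

Compound list
1 | chloroacetaldehyde dimethyl acetal (2-chloro-1,1-dimethoxyethane) | COC(CCl)OC | starting material
2 | prenyl bromide (1-bromo-3-methylbut-2-ene) | CC(C)=CCBr | starting material
3 | sodium methoxyacetylide | COC#C[Na] | intermediate
4 | 1-methoxy-5-methylhex-4-en-1-yne | COC#CCC=C(C)C | intermediate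
5 | 5-methylhex-4-enoic acid | CC(C)=CCCC(=O)O | starting material
6 | 5-methylhex-4-enoyl chloride | CC(C)=CCCC(=O)Cl | intermediate
7 | prenylketene (5-methylhexa-1,4-dien-1-one) | CC(C)=CCC=C=O | intermediate
8 | 3-methoxy-2,4-bis(3-methylbut-2-enyl)cyclobut-2-en-1-one (racemic at C4) | COC1=C(CC=C(C)C)C(=O)C1CC=C(C)C | intermediate
9 | acetylene | C#C | starting material
10 | lithium acetylide | [Li]C#C | intermediate
11 | lithium ethynolate | [Li]OC#C | intermediate
12 | ethynyloxy(triisopropyl)silane | C#CO[Si](C(C)C)(C(C)C)C(C)C | intermediate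
13 | (3Z)-3-methoxy-7-methyl-2-(3-methylbut-2-enyl)octa-1,3,6-trien-1-one (vinylketene; C5 trans to C2) | O=C=C(CC=C(C)C)/C(OC)=C/CC=C(C)C | intermediate
14 | 4-[(1Z)-1-methoxy-5-methylhexa-1,4-dienyl]-4-(3-methylbut-2-enyl)-3-(triisopropylsilyloxy)cyclobut-2-en-1-one (racemic) | O=C1C=C(O[Si](C(C)C)(C(C)C)C(C)C)C1(CC=C(C)C)/C(OC)=C/CC=C(C)C | intermediate
15 | (3E,5Z)-5-methoxy-9-methyl-4-(3-methylbut-2-enyl)-3-(triisopropylsilyloxy)deca-1,3,5,8-tetraen-1-one (dienylketene; C2 and C5 cis) | O=C=C/C(O[Si](C(C)C)(C(C)C)C(C)C)=C(CC=C(C)C)\C(OC)=C\CC=C(C)C | intermediate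
16 | 5-methoxy-4,6-bis(3-methylbut-2-enyl)-3-(triisopropylsilyloxy)cyclohexa-2,4-dien-1-one (racemic) | O=C1C=C(O[Si](C(C)C)(C(C)C)C(C)C)C(CC=C(C)C)=C(OC)C1CC=C(C)C | intermediate
17 | 3-methoxy-2,4-bis(3-methylbut-2-enyl)-5-(triisopropylsilyloxy)phenol | COc1c(CC=C(C)C)c(O)cc(O[Si](C(C)C)(C(C)C)C(C)C)c1CC=C(C)C | intermediate
18 | 5-methoxy-4,6-bis(3-methylbut-2-enyl)benzene-1,3-diol (present as its tetrabutylammonium phenoxide) | COc1c(CC=C(C)C)c(O)cc(O)c1CC=C(C)C | intermediate
19 | 2-methoxy-4,6-bis(methoxymethoxy)-1,3-bis(3-methylbut-2-enyl)benzene | COCOc1cc(OCOC)c(CC=C(C)C)c(OC)c1CC=C(C)C | intermediate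
20 | 3-hydroxybenzaldehyde | O=Cc1cccc(O)c1 | starting material
21 | 3-(methoxymethoxy)benzaldehyde | COCOc1cccc(C=O)c1 | intermediate
22 | [4-methoxy-2,6-bis(methoxymethoxy)-3,5-bis(3-methylbut-2-enyl)phenyl]lithium | [Li]c1c(OCOC)c(CC=C(C)C)c(OC)c(CC=C(C)C)c1OCOC | intermediate
23 | [4-methoxy-2,6-bis(methoxymethoxy)-3,5-bis(3-methylbut-2-enyl)phenyl][3-(methoxymethoxy)phenyl]methanol (racemic) | COCOc1cccc(c1)C(O)c1c(OCOC)c(CC=C(C)C)c(OC)c(CC=C(C)C)c1OCOC | intermediate
24 | [4-methoxy-2,6-bis(methoxymethoxy)-3,5-bis(3-methylbut-2-enyl)phenyl][3-(methoxymethoxy)phenyl]methanone | COCOc1cccc(c1)C(=O)c1c(OCOC)c(CC=C(C)C)c(OC)c(CC=C(C)C)c1OCOC | intermediate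
25 | (2,6-dihydroxy-4-methoxy-3,5-bis(3-methylbut-2-enyl)phenyl)(3-hydroxyphenyl)methanone (achiral) | COc1c(CC=C(C)C)c(O)c(C(=O)c2cccc(O)c2)c(O)c1CC=C(C)C | target

Total step count: 10
Longest linear sequence: 7 steps (1, 3, 5, 6, 8, 9, 10)

Steps most likely to fail

1. Step 5. The vinylogous-ester cyclobutenone may open sluggishly. The vinylketene may dimerise or acylate the product phenol faster than it adds the ynol ether. The siloxyalkyne may isomerise to a silylketene on prolonged heating. The fallback gives up the pericyclic construction of ring A and uses a preformed phloroglucinol ring; it sets out from 21 and 2 and comes back to the route at 25. 5-Methoxyresorcinol F1 is protected with MOMCl/i-Pr2NEt to 1-methoxy-3,5-bis(methoxymethoxy)benzene F2. This is lithiated with n-BuLi between the two MOM ethers to [4-methoxy-2,6-bis(methoxymethoxy)phenyl]lithium F3, which adds to 21 to give [4-methoxy-2,6-bis(methoxymethoxy)phenyl][3-(methoxymethoxy)phenyl]methanol F4. Dess–Martin oxidation should give [4-methoxy-2,6-bis(methoxymethoxy)phenyl][3-(methoxymethoxy)phenyl]methanone F5, and HCl/MeOH should give (2,6-dihydroxy-4-methoxyphenyl)(3-hydroxyphenyl)methanone F6. Double C-prenylation of the ring-A phenoxide of F6 with 2 (aq. KOH, two equivalents of base so that only the acidic ring-A phenols are ionised) at the free positions C3 and C5 should then deliver 25.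

2. Step 4. Monolithium acetylide may disproportionate on warming before oxygen transfer is complete, and the unhindered ynolate may be silylated on carbon to give a silylketene. The fallback generates the ynolate by fragmentation instead of oxidation; it replaces 9 and 10, sets out from commercial 3-phenylisoxazole F7 and comes back to the route at 11. Lithiation of F7 at C5 (n-BuLi, THF, −78 °C) gives 5-lithio-3-phenylisoxazole F8, which should undergo cycloreversion on warming to benzonitrile and 11. Silylation with TIPSOTf as in step 4 then gives 12, separated from benzonitrile by distillation.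

3. Step 3. Ammonium-salt-promoted dimerisation of the aldoketene may outrun the cycloaddition, and the vinylogous ester product may hydrolyse on work-up. The fallback generates the same ketene without base or salts by a photochemical Wolff rearrangement; it sets out from 4 and comes back to the route at 8 by way of 7. 4-Methylpent-3-enoic acid F9 is converted with oxalyl chloride into 4-methylpent-3-enoyl chloride F10 and then with trimethylsilyldiazomethane into 1-diazo-5-methylhex-4-en-2-one F11. Irradiation of F11 (λ > 300 nm, CH2Cl2, rt) in the presence of 4 should release 7 at low stationary concentration, which is trapped by 4 to give 8.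

Further compounds
F1 | step 5 | 5-methoxyresorcinol (5-methoxybenzene-1,3-diol) | COc1cc(O)cc(O)c1
F2 | step 5 | 1-methoxy-3,5-bis(methoxymethoxy)benzene | COCOc1cc(OC)cc(OCOC)c1
F3 | step 5 | [4-methoxy-2,6-bis(methoxymethoxy)phenyl]lithium | [Li]c1c(OCOC)cc(OC)cc1OCOC
F4 | step 5 | [4-methoxy-2,6-bis(methoxymethoxy)phenyl][3-(methoxymethoxy)phenyl]methanol (racemic) | COCOc1cccc(c1)C(O)c1c(OCOC)cc(OC)cc1OCOC
F5 | step 5 | [4-methoxy-2,6-bis(methoxymethoxy)phenyl][3-(methoxymethoxy)phenyl]methanone | COCOc1cccc(c1)C(=O)c1c(OCOC)cc(OC)cc1OCOC
F6 | step 5 | (2,6-dihydroxy-4-methoxyphenyl)(3-hydroxyphenyl)methanone | COc1cc(O)c(C(=O)c2cccc(O)c2)c(O)c1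
F7 | step 4 | 3-phenylisoxazole | c1ccc(cc1)-c1ccon1
F8 | step 4 | 5-lithio-3-phenylisoxazole | [Li]c1cc(no1)-c1ccccc1
F9 | step 3 | 4-methylpent-3-enoic acid | CC(C)=CCC(=O)O
F10 | step 3 | 4-methylpent-3-enoyl chloride | CC(C)=CCC(=O)Cl
F11 | step 3 | 1-diazo-5-methylhex-4-en-2-one | CC(C)=CCC(=O)C=[N+]=[N-]
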